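At the time of reading, 10 h, two things are wanted: where the coupling stopped, and how much target has lasted since.

| flask | starting material | coupling partner | second substrate | third substrate | remark | time |
|---|---|---|---|---|---|---|
| beta | 0.25 M (in portions, 2) | 1.7 equiv | 5 equiv | 0.20 equiv | run made earlier; portions every 1.0 h |  |
| theta | 0.25 M (in portions, 2) | 2.6 equiv | 5 equiv | 0.20 equiv | run made earlier; portions every 1.0 h |  |
| gamma | 0.12 M (in portions, 2) | 1.2 equiv | 5 equiv | 0.20 equiv | run made earlier; portions every 1.0 h |  |
| south-east | 0.25 M | 1.20 equiv | 5.00 equiv | 0.200 equiv | everything together at the start | 10 h |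
| south-west | 0.25 M (in portions, 2) | 1.20 equiv | 5.00 equiv | 0.200 equiv | the portions of starting material follow each other after 1.0 h, the first at the start | 10 h |

| run | time / h | target / % | starting material / % |
|---|---|---|---|
| beta | 2.00 | 31.4 | 63.3 |
| beta | 4.00 | 27.0 | 63.1 |
| beta | 6.00 | 24.2 | 63.6 |
| beta | 8.00 | 20.7 | 64.6 |
| beta | 10.0 | 19.5 | 63.5 |
| theta | 0.833 | 42.5 | 6.1 |
| theta | 2.50 | 38.0 | 54.3 |
| theta | 5.00 | 31.7 | 55.2 |
| theta | 8.00 | 25.9 | 54.9 |
| theta | 10.0 | 23.9 | 55.4 |
| gamma | 2.00 | 21.5 | 75.5 |
| gamma | 4.00 | 18.4 | 75.0 |
| gamma | 6.00 | 16.2 | 75.4 |
| gamma | 8.00 | 15.0 | 74.7 |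
| gamma | 10.0 | 11.7 | 75.4 |

(standard deviation of a reading: 0.5 percentage points)

- the earlier runs were read with a standard deviation of 0.5 percentage points

- which of the two ends with the higher amount of target, in percent of the starting material charged ("neither" if they lie within 2 percentage points) (south-east / south-west / neither)
- target at the end, in percent of the starting material charged, south-east
- target at the end, in percent of the starting material charged, south-west

In the beta run, starting material reads 63.3% at 2.00 h and 63.5% at 10.0 h, so turnover has stopped although 1.7 equiv of coupling partner went in. The partner, taken here as the limiting reagent, must also be lost elsewhere.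

The turnovers can be counted as: partner charged = starting material consumed + r·ln(starting material offered / starting material left), in charges of starting material, with the late portion taken as idle. Beta gives r = 1.01, the rival number: partner lost elsewhere per unit fall in the logarithm of starting material. Theta, at 0.833 h, gives 1.03, but gamma, at 0.12 M, gives 1.42. Beta and theta, both at 0.25 M, agree at 1.7 equiv and 2.6 equiv, while gamma differs from them in concentration and in partner charge. The reckoning below carries the beta number down to 1.20 equiv at 0.25 M as an assumption, a charge that no earlier run at that concentration shows.

With 1.20 equiv, my reckoning has south-east consuming 50.1% of the charge, and south-west less, 30.5%. In theta at 10.0 h, target is 53.6% of what was consumed, which gives 26.9% and 16.3%.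

The forecast says south-east, with 27% (23% to 30.5%) and 16.3% (14% to 18.5%), reading that “the coupling partner is gone by about 1 h”.

The flask gives 23.7% for south-east and 14.4% for south-west, so south-east ends higher, as forecast.

    starting material + coupling partner → target (k = 0.710 M⁻¹ min⁻¹)
    second substrate + coupling partner → second product (k = 0.110 M⁻¹ min⁻¹)
    third substrate + coupling partner → third product (k = 3.70 M⁻¹ min⁻¹)
    coupling partner → decomposed reagent (k = 0.0330 min⁻¹)
    target ⇌ isomer of the product (K = 2.60, k = 0.00130 min⁻¹)

At 0.0471 h in south-west, the second substrate takes 2.1 times the partner that starting material takes. The constants put the rival number at 0.961, against 1.01 read from beta.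

For the neighbour of south-west with 3.00 equiv of partner, r leaves 4.21% of the charge from the first portion, which gives 24.5% target. The simulation has 24.7%.

(The runs stem from a simulated flask for substances that don't exist; noise was put on by code.)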